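**Strategy.** The route rests on cutting pyran ring A at the enol-ether double bond C3=C4 and at the ring-fusion bond C4a–C8a, and ring B at C7–C8. C4 is a latent aldehyde carbon, C4a its α-carbon and C8a–C8 a former nitroalkene, so C4(HO)–C4a–C8a–C8(NO2) is a γ-nitro aldehyde; the tertiary carbinol C7 beside C8 is a nitro-aldol retron. In one pot an amine-catalysed Michael addition (C4a–C8a), an intramolecular Horner–Wadsworth–Emmons olefination with an O2-tethered α-alkoxy phosphonate (C3=C4) and a Henry cyclisation (C7–C8) should turn a hydroxy keto aldehyde (as its lactol) and an acyclic nitroalkene phosphonate into the bicyclic core with C8a fixed.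

Key step: step 7

Remark: atoms are numbered as in 1H-isochromene (C1, O2, C3, C4, C4a, C5–C8, C8a); ring A is the pyran ring, ring B the carbocycle. The C6 carbinol centre in 3–5 and 15–17 and the phosphonate-bearing carbon in 10–15 are used as stereo-random mixtures, because both centres are destroyed later.

Step 1
Reactants: 1 pent-4-enal; 2 ethyl vinyl ether
Product: 4 3-hydroxyhept-6-en-2-one (racemic), via 2-ethoxyhepta-1,6-dien-3-ol 3 (not isolated)
Conditions: 2, t-BuLi, THF, −78 to 0 °C; then 1, −78 °C; then 1 M HCl, THF, 0 °C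
Reagents that add atoms: water, O
Why: 1-Ethoxyvinyllithium is an acetyl anion equivalent that adds 1,2 to the aldehyde, and mild acid hydrolysis of the enol ether should unmask the α-hydroxy methyl ketone (acyl anion addition).

Step 2
Reactants: 4 3-hydroxyhept-6-en-2-one
Product: 5 5-acetyloxolan-2-ol (lactol form of 4-hydroxy-5-oxohexanal; diastereomer mixture)
Conditions: O3, CH2Cl2/MeOH, −78 °C; then Me2S, −78 °C to rt
Reagents that add atoms: ozone, [O-][O+]=O
Why: Ozonolysis of the terminal alkene with reductive work-up should give the aldehyde, which closes onto the neighbouring hydroxyl as the five-membered lactol.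

Step 3
Reactants: 6 ethyl (2E)-4-oxobut-2-enoate; 7 prop-2-en-1-ol
Product: 8 ethyl (2E)-4,4-bis(prop-2-enyloxy)but-2-enoate
Conditions: 7 (4 equiv), p-TsOH·H2O (cat.), cyclohexane, reflux, Dean–Stark trap
Reagents that add atoms: none
Why: Acid-catalysed acetalisation of the aldehyde with azeotropic removal of water should give the diallyl acetal and leave the ester and the E-alkene untouched.

Step 4
Reactants: 8 ethyl (2E)-4,4-bis(prop-2-enyloxy)but-2-enoate; 9 triethyl phosphite
Product: 10 ethyl (2E)-4-(diethoxyphosphoryl)-4-(prop-2-enyloxy)but-2-enoate (racemic)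
Conditions: 9, BF3·OEt2 (0.3 equiv), CH2Cl2, −20 °C to rt
Reagents that add atoms: none
Why: Lewis-acid ionisation of the acetal to the oxocarbenium ion, capture by the phosphite and dealkylation of the phosphonium ion (Michaelis–Arbuzov-type reaction of acetals) should give the α-alkoxy phosphonate.

Step 5
Reactants: 10 ethyl (2E)-4-(diethoxyphosphoryl)-4-(prop-2-enyloxy)but-2-enoate
Product: 11 ethyl (2E)-4-(diethoxyphosphoryl)-4-(2-oxoethoxy)but-2-enoate
Conditions: OsO4 (2 mol %), NaIO4 (4 equiv), 2,6-lutidine, dioxane/H2O, rt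
Reagents that add atoms: sodium periodate, [Na+].[O-]I(=O)(=O)=O; water, O
Why: Lemieux–Johnson cleavage should take the electron-richer terminal allyl alkene in preference to the electron-poor enoate and give the alkoxyacetaldehyde.

Step 6
Reactants: 11 ethyl (2E)-4-(diethoxyphosphoryl)-4-(2-oxoethoxy)but-2-enoate; 12 nitromethane
Product: 14 ethyl (2E)-4-(diethoxyphosphoryl)-4-{[(2E)-3-nitroprop-2-en-1-yl]oxy}but-2-enoate, via nitro alcohol 13 (not isolated)
Conditions: 12 (5 equiv), Et3N (0.2 equiv), THF, 0 °C; then MsCl, Et3N, −20 to 0 °C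
Reagents that add atoms: none
Why: Henry addition of nitromethane to the aldehyde, then mesylation and E1cB elimination, should give the (E)-nitroalkene, the weak amine base leaving the less acidic phosphonate untouched.

Step 7
Reactants: 5 5-acetyloxolan-2-ol; 14 ethyl (2E)-4-(diethoxyphosphoryl)-4-{[(2E)-3-nitroprop-2-en-1-yl]oxy}but-2-enoate
Product: 17 ethyl (2E)-3-[(4aR,7S,8S,8aR)-6,7-dihydroxy-7-methyl-8-nitro-4a,5,6,7,8,8a-hexahydro-1H-isochromen-3-yl]prop-2-enoate (C6 epimers), via Michael adduct 15 (not isolated), via dihydropyran 16 (not isolated)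
Conditions: 5 (1.5 equiv), (S)-2-[diphenyl(trimethylsilyloxy)methyl]pyrrolidine (10 mol %), 4-nitrophenol (10 mol %), MeCN, 0 °C to rt; then Cs2CO3 (3 equiv), EtOH, 0 °C to rt
Reagents that add atoms: none
Why: The aldehyde form of lactol 5 condenses with the secondary amine to an E-enamine, one face of which is shielded by the diphenyl(silyloxy)methyl group, and this adds to nitroalkene 14 through the acyclic synclinal transition state usual for enamine–nitroalkene Michael additions, forming C4a–C8a and setting C8a under catalyst control with C4a syn to it. After the base is added, the α-alkoxy phosphonate carbanion attacks the aldehyde carbon C4 (released from its lactol) and loss of diethyl phosphate closes ring A as the endocyclic enol ether C3=C4 (six-membered ring closed by intramolecular Horner–Wadsworth–Emmons olefination), while the nitronate at C8 adds to the methyl ketone in a 6-exo-trig Henry reaction that closes ring B through C7–C8. The closest known reaction type is the one-pot organocatalytic Michael/Henry/Horner–Wadsworth–Emmons sequence of dialdehydes with nitroalkenes and phosphonates. C7 and C8 should be set under thermodynamic control of the reversible nitro-aldol step, in a chair that has the C8a–C1 bond, the nitro group and the C7 methyl equatorial and the C7 hydroxyl axial; C4a and C6 are removed later. The step needs olefination of the aldehyde and not the ketone (six- against eight-membered ring) and Henry attack on the ketone and not the aldehyde (six- against four-membered ring), and both are secured by ring size.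

Step 8
Reactants: 17 ethyl (2E)-3-[(4aR,7S,8S,8aR)-6,7-dihydroxy-7-methyl-8-nitro-4a,5,6,7,8,8a-hexahydro-1H-isochromen-3-yl]prop-2-enoate
Product: 18 ethyl (2E)-3-[(7S,8S,8aR)-7-hydroxy-7-methyl-8-nitro-6-oxo-6,7,8,8a-tetrahydro-1H-isochromen-3-yl]prop-2-enoate
Conditions: IBX (4 equiv), 4-methoxypyridine N-oxide (4 equiv), DMSO, rt to 45 °C
Reagents that add atoms: none
Why: IBX should first oxidise the secondary C6 carbinol (the tertiary C7 carbinol is inert) and then dehydrogenate the ketone on its only enolisable side, C5, to the C4a=C5 enone conjugated with the enol ether (IBX oxidation and α,β-dehydrogenation), which removes the C4a and C6 stereocentres.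

Step 9
Reactants: 18 ethyl (2E)-3-[(7S,8S,8aR)-7-hydroxy-7-methyl-8-nitro-6-oxo-6,7,8,8a-tetrahydro-1H-isochromen-3-yl]prop-2-enoate
Product: 19 ethyl (2E)-3-[(7R,8aS)-7-hydroxy-7-methyl-6,8-dioxo-6,7,8,8a-tetrahydro-1H-isochromen-3-yl]prop-2-enoate
Conditions: NaOEt (1.1 equiv), EtOH, −20 °C; then aq. TiCl3 (4.5 equiv), NH4OAc buffer (pH 5–6), THF, 0 °C to rt
Reagents that add atoms: water, O
Why: In this reductive Nef reaction the nitronate of the secondary nitro group is reduced by TiCl3 to the imine, which should hydrolyse in the buffered medium to the C8 ketone without exposing the base-labile product to base.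

Step 10
Reactants: 19 ethyl (2E)-3-[(7R,8aS)-7-hydroxy-7-methyl-6,8-dioxo-6,7,8,8a-tetrahydro-1H-isochromen-3-yl]prop-2-enoate
Product: 20 ethyl (2E)-3-[(7S,8S,8aS)-7,8-dihydroxy-7-methyl-6-oxo-6,7,8,8a-tetrahydro-1H-isochromen-3-yl]prop-2-enoate
Conditions: NaBH4 (1 equiv), EtOH/THF, −78 °C; AcOH quench
Reagents that add atoms: none
Why: The saturated C8 ketone should be reduced in preference to the C6 carbonyl, which is deactivated as a doubly vinylogous ester, and axial hydride delivery anti to the axial C7 hydroxyl (polar Felkin–Anh control) should give the equatorial C8 alcohol, cis to the C7 hydroxyl and trans to C1.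

Step 11
Reactants: 21 2,4-dihydroxy-6-methylbenzoic acid (orsellinic acid)
Product: 22 2,4-bis(acetyloxy)-6-methylbenzoic acid
Conditions: Ac2O (3 equiv), pyridine, DMAP (cat.), 0 °C to rt; then H2O/THF
Reagents that add atoms: acetic anhydride, CC(=O)OC(C)=O
Why: Acetylation should mask both phenols for the acid chloride formation, the mixed anhydride at the carboxyl group being hydrolysed on aqueous work-up.

Step 12
Reactants: 20 ethyl (2E)-3-[(7S,8S,8aS)-7,8-dihydroxy-7-methyl-6-oxo-6,7,8,8a-tetrahydro-1H-isochromen-3-yl]prop-2-enoate; 22 2,4-bis(acetyloxy)-6-methylbenzoic acid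
Product: 24 (7S,8S,8aS)-3-[(1E)-3-ethoxy-3-oxoprop-1-en-1-yl]-7-hydroxy-7-methyl-6-oxo-6,7,8,8a-tetrahydro-1H-isochromen-8-yl 2,4-bis(acetyloxy)-6-methylbenzoate, via acid chloride 23 (not isolated)
Conditions: 22, (COCl)2, DMF (cat.), CH2Cl2, 0 °C to rt, evaporate; then 20, DMAP (1.5 equiv), Et3N, CH2Cl2, 0 to 35 °C
Reagents that add atoms: oxalyl chloride, ClC(=O)C(Cl)=O (supplies the chlorine of 23)
Why: Acid chloride formation and DMAP-mediated acyl transfer should esterify the secondary C8 hydroxyl, the tertiary C7 hydroxyl being too hindered (nucleophilic acyl substitution).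

Step 13
Reactants: 24 (7S,8S,8aS)-3-[(1E)-3-ethoxy-3-oxoprop-1-en-1-yl]-7-hydroxy-7-methyl-6-oxo-6,7,8,8a-tetrahydro-1H-isochromen-8-yl 2,4-bis(acetyloxy)-6-methylbenzoate
Product: 25 Pinophilin G
Conditions: LiOH·H2O (6 equiv), THF/H2O, 0 °C; then 1 M HCl to pH 3
Reagents that add atoms: lithium hydroxide, [Li+].[OH-]
Why: Hydroxide should cleave the two aryl acetates and the ethyl ester, whereas the 2,6-disubstituted benzoate at C8 is shielded and, once the phenoxides have formed, deactivated (ester hydrolysis).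

**Compound list**

1 | pent-4-enal | C=CCCC=O | starting material
2 | ethyl vinyl ether | C=COCC | starting material
3 | 2-ethoxyhepta-1,6-dien-3-ol (racemic; not isolated) | C=CCCC(O)C(=C)OCC | intermediate
4 | 3-hydroxyhept-6-en-2-one (racemic) | CC(=O)C(O)CCC=C | intermediate
5 | 5-acetyloxolan-2-ol (lactol of 4-hydroxy-5-oxohexanal; diastereomer mixture) | CC(=O)C1CCC(O)O1 | intermediate
6 | ethyl (2E)-4-oxobut-2-enoate | CCOC(=O)/C=C/C=O | starting material
7 | prop-2-en-1-ol | C=CCO | starting material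
8 | ethyl (2E)-4,4-bis(prop-2-enyloxy)but-2-enoate | CCOC(=O)/C=C/C(OCC=C)OCC=C | intermediate
9 | triethyl phosphite | CCOP(OCC)OCC | starting material
10 | ethyl (2E)-4-(diethoxyphosphoryl)-4-(prop-2-enyloxy)but-2-enoate (racemic) | CCOC(=O)/C=C/C(OCC=C)P(=O)(OCC)OCC | intermediate
11 | ethyl (2E)-4-(diethoxyphosphoryl)-4-(2-oxoethoxy)but-2-enoate (racemic) | CCOC(=O)/C=C/C(OCC=O)P(=O)(OCC)OCC | intermediate
12 | nitromethane | C[N+](=O)[O-] | starting material
13 | ethyl (2E)-4-(diethoxyphosphoryl)-4-(2-hydroxy-3-nitropropoxy)but-2-enoate (diastereomer mixture; not isolated) | CCOC(=O)/C=C/C(OCC(O)C[N+](=O)[O-])P(=O)(OCC)OCC | intermediate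
14 | ethyl (2E)-4-(diethoxyphosphoryl)-4-{[(2E)-3-nitroprop-2-en-1-yl]oxy}but-2-enoate (racemic) | CCOC(=O)/C=C/C(OC/C=C/[N+](=O)[O-])P(=O)(OCC)OCC | intermediate
15 | ethyl (2E)-4-(diethoxyphosphoryl)-4-{[(2R,3R)-3-formyl-5-hydroxy-2-(nitromethyl)-6-oxoheptyl]oxy}but-2-enoate (open form; mixture at the carbinol and phosphonate carbons; not isolated) | O=C[C@H](CC(O)C(C)=O)[C@H](C[N+](=O)[O-])COC(/C=C/C(=O)OCC)P(=O)(OCC)OCC | intermediate
16 | ethyl (2E)-3-[(3R,4R)-4-(2-hydroxy-3-oxobutyl)-3-(nitromethyl)-3,4-dihydro-2H-pyran-6-yl]prop-2-enoate (carbinol epimers; not isolated) | CCOC(=O)/C=C/C1=C[C@H](CC(O)C(C)=O)[C@H](C[N+](=O)[O-])CO1 | intermediate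
17 | ethyl (2E)-3-[(4aR,7S,8S,8aR)-6,7-dihydroxy-7-methyl-8-nitro-4a,5,6,7,8,8a-hexahydro-1H-isochromen-3-yl]prop-2-enoate (C6 epimers; 4a-H and 8a-H cis) | [O-][N+](=O)[C@H]1[C@@H]2COC(/C=C/C(=O)OCC)=C[C@@H]2CC(O)[C@@]1(C)O | intermediate
18 | ethyl (2E)-3-[(7S,8S,8aR)-7-hydroxy-7-methyl-8-nitro-6-oxo-6,7,8,8a-tetrahydro-1H-isochromen-3-yl]prop-2-enoate | [O-][N+](=O)[C@H]1[C@@H]2COC(/C=C/C(=O)OCC)=CC2=CC(=O)[C@@]1(C)O | intermediate
19 | ethyl (2E)-3-[(7R,8aS)-7-hydroxy-7-methyl-6,8-dioxo-6,7,8,8a-tetrahydro-1H-isochromen-3-yl]prop-2-enoate | O=C1[C@@H]2COC(/C=C/C(=O)OCC)=CC2=CC(=O)[C@@]1(C)O | intermediate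
20 | ethyl (2E)-3-[(7S,8S,8aS)-7,8-dihydroxy-7-methyl-6-oxo-6,7,8,8a-tetrahydro-1H-isochromen-3-yl]prop-2-enoate | O[C@H]1[C@@H]2COC(/C=C/C(=O)OCC)=CC2=CC(=O)[C@@]1(C)O | intermediate
21 | 2,4-dihydroxy-6-methylbenzoic acid (orsellinic acid) | Cc1cc(O)cc(O)c1C(=O)O | starting material
22 | 2,4-bis(acetyloxy)-6-methylbenzoic acid | Cc1cc(OC(C)=O)cc(OC(C)=O)c1C(=O)O | intermediate
23 | 2,4-bis(acetyloxy)-6-methylbenzoyl chloride (not isolated) | Cc1cc(OC(C)=O)cc(OC(C)=O)c1C(Cl)=O | intermediate
24 | (7S,8S,8aS)-3-[(1E)-3-ethoxy-3-oxoprop-1-en-1-yl]-7-hydroxy-7-methyl-6-oxo-6,7,8,8a-tetrahydro-1H-isochromen-8-yl 2,4-bis(acetyloxy)-6-methylbenzoate | Cc1cc(OC(C)=O)cc(OC(C)=O)c1C(=O)O[C@H]1[C@@H]2COC(/C=C/C(=O)OCC)=CC2=CC(=O)[C@@]1(C)O | intermediate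
25 | Pinophilin G, (2E)-3-[(7S,8S,8aS)-8-[(2,4-dihydroxy-6-methylbenzoyl)oxy]-7-hydroxy-7-methyl-6-oxo-6,7,8,8a-tetrahydro-1H-isochromen-3-yl]prop-2-enoic acid | Cc1cc(O)cc(O)c1C(=O)O[C@H]1[C@@H]2COC(/C=C/C(=O)O)=CC2=CC(=O)[C@@]1(C)O | target

**Step count.** Total: 13 steps. Longest linear sequence: 10 steps (steps 3–10, 12 and 13, starting from 6).

**Steps most likely to fail**

Step 7. The reversible nitro-aldol closure of ring B may stall at the open nitro ketone or close with poor control of the C7 configuration. Fallback, setting out from 16 and returning at 18: the one-pot sequence is stopped after the olefination by using LiCl and iPr2NEt in MeCN in place of Cs2CO3 in EtOH, and 16 is isolated. Its carbinol is oxidised with DMP (NaHCO3, CH2Cl2) to the 1,2-diketone ethyl (2E)-3-[(3R,4R)-4-(2,3-dioxobutyl)-3-(nitromethyl)-3,4-dihydro-2H-pyran-6-yl]prop-2-enoate F1. The more electrophilic terminal acetyl carbonyl of this diketone is then closed onto the nitronate in a separate, catalyst-controlled six-membered Henry reaction (the appropriate pseudoenantiomer of a bifunctional cinchona-derived thiourea, 10 mol %, toluene, −20 °C), which should give the keto nitro alcohol ethyl (2E)-3-[(4aR,7S,8S,8aR)-7-hydroxy-7-methyl-8-nitro-6-oxo-4a,5,6,7,8,8a-hexahydro-1H-isochromen-3-yl]prop-2-enoate F2. Dehydrogenation of this ketone with IBX and 4-methoxypyridine N-oxide in DMSO then leads to 18.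

Step 9. Formation of the nitronate next to the tertiary carbinol may trigger retro-nitro-aldol ring opening or elimination before the reduction takes place. Fallback, setting out from 18 and returning at 19: the nitro group is reduced without a strong base (SnCl2·2H2O, PhSH, Et3N, MeCN, rt) to the oxime ethyl (2E)-3-[(7S,8aR)-7-hydroxy-8-(hydroxyimino)-7-methyl-6-oxo-6,7,8,8a-tetrahydro-1H-isochromen-3-yl]prop-2-enoate F3. This oxime is cleaved by transoximation with aqueous glyoxylic acid and NaOAc in THF to ketone 19.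

Step 10. Hydride may be delivered to the wrong face of the C8 carbonyl, so that the alcohol trans to the C7 hydroxyl forms.

**Further compounds**

F1 | step 7 | ethyl (2E)-3-[(3R,4R)-4-(2,3-dioxobutyl)-3-(nitromethyl)-3,4-dihydro-2H-pyran-6-yl]prop-2-enoate | CCOC(=O)/C=C/C1=C[C@H](CC(=O)C(C)=O)[C@H](C[N+](=O)[O-])CO1
F2 | step 7 | ethyl (2E)-3-[(4aR,7S,8S,8aR)-7-hydroxy-7-methyl-8-nitro-6-oxo-4a,5,6,7,8,8a-hexahydro-1H-isochromen-3-yl]prop-2-enoate | [O-][N+](=O)[C@H]1[C@@H]2COC(/C=C/C(=O)OCC)=C[C@@H]2CC(=O)[C@@]1(C)O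
F3 | step 9 | ethyl (2E)-3-[(7S,8aR)-7-hydroxy-8-(hydroxyimino)-7-methyl-6-oxo-6,7,8,8a-tetrahydro-1H-isochromen-3-yl]prop-2-enoate | ON=C1[C@@H]2COC(/C=C/C(=O)OCC)=CC2=CC(=O)[C@@]1(C)O
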